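**Assumption:** the target has no stereocentre or other stereo-element, so the given SMILES defines it fully and no stereocontrol is needed.

## Retrosynthetic overview

1. Target 20 ⇐ 19 by hydrogenolysis of three benzyl groups; 19 ⇐ 18 by hydrolysis of two dioxolanes.
2. 18 ⇐ ring A acid 9 + ring B phenol 17 (depside ester bond, made last among the skeletal bonds).
3. 9 and 17 ⇐ keto esters 7 and 13; each ArCH2–C(=O) bond comes from a crossed Claisen-type condensation of the lateral (vinylogous) ester enolate of a protected methyl orsellinate (5 or 11) with the hexanoyl donor 3.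
4. 5 and 11 ⇐ methyl orsellinate 4; 3 ⇐ hexanoyl chloride 1 + N,O-dimethylhydroxylamine hydrochloride 2.
5. Ring order: no carbocycle is built, both benzene rings come from 4; the only rings formed are the two temporary dioxolanes (steps 4 and 9), opened again in step 14.

## Route

**Step 1**
Reactants: 1 hexanoyl chloride; 2 N,O-dimethylhydroxylamine hydrochloride
Product: 3 N-methoxy-N-methylhexanamide
Conditions: K2CO3 (4 equiv), EtOAc/H2O 1:1, 0 °C → rt
Reagents that add atoms: none
Why: Schotten–Baumann N-acylation of the amine, freed from its salt by K2CO3, gives the Weinreb amide cleanly.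

**Step 2**
Reactants: 4 methyl 2,4-dihydroxy-6-methylbenzoate (methyl orsellinate)
Product: 5 methyl 2,4-bis(benzyloxy)-6-methylbenzoate
Conditions: BnBr (2.5 equiv), K2CO3 (3 equiv), DMF, 60 °C
Reagents that add atoms: benzyl bromide, BrCc1ccccc1
Why: Double Williamson etherification (warm DMF is needed for the chelated 2-OH) installs benzyl ethers that survive LDA, KOH and mild acid and leave by hydrogenolysis at the end.

**Step 3**
Reactants: 5 methyl 2,4-bis(benzyloxy)-6-methylbenzoate; 3 N-methoxy-N-methylhexanamide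
Product: 7 methyl 2,4-bis(benzyloxy)-6-(2-oxoheptyl)benzoate, via benzylic lithio ester 6 (not isolated)
Conditions: LiN(iPr)2 (LDA, 2.2 equiv), THF, −78 °C; then 3 (1.3 equiv), −78 °C; then 1 M HCl quench
Reagents that add atoms: none
Why: LDA deprotonates the ortho-methyl group to the vinylogous ester enolate, whose crossed Claisen-type C-acylation by the Weinreb amide delivers one acyl group only, while the 2,6-disubstituted ester resists self-condensation.

**Step 4**
Reactants: 7 methyl 2,4-bis(benzyloxy)-6-(2-oxoheptyl)benzoate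
Product: 8 methyl 2,4-bis(benzyloxy)-6-[(2-pentyl-1,3-dioxolan-2-yl)methyl]benzoate
Conditions: TMSOCH2CH2OTMS (2 equiv), TMSOTf (5 mol %), CH2Cl2, −78 → −20 °C; pyridine quench
Reagents that add atoms: 1,2-bis(trimethylsilyloxy)ethane, C[Si](C)(C)OCCO[Si](C)(C)C
Why: Noyori ketalisation, driven by Si–O–Si bond formation, masks the ketone at low temperature without the heat and protic acid that would favour enol-lactonisation onto the neighbouring ester.

**Step 5**
Reactants: 8 methyl 2,4-bis(benzyloxy)-6-[(2-pentyl-1,3-dioxolan-2-yl)methyl]benzoate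
Product: 9 2,4-bis(benzyloxy)-6-[(2-pentyl-1,3-dioxolan-2-yl)methyl]benzoic acid
Conditions: KOH (10 equiv), DMSO/H2O 4:1, 90 °C; then cold aq. KHSO4 to pH 4
Reagents that add atoms: potassium hydroxide, [K+].[OH-]
Why: Saponification of the hindered ester needs hot KOH, which the dioxolane and benzyl ethers tolerate, whereas a free ketone would cyclise onto the ester (intramolecular Claisen or enol lactone).

**Step 6**
Reactants: 4 methyl 2,4-dihydroxy-6-methylbenzoate
Product: 10 methyl 4-(benzyloxy)-2-hydroxy-6-methylbenzoate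
Conditions: BnBr (1.05 equiv), K2CO3 (1.2 equiv), acetone, reflux
Reagents that add atoms: benzyl bromide, BrCc1ccccc1
Why: Regioselective Williamson etherification: the 4-OH is the more acidic, unchelated phenol, while the 2-OH is hydrogen-bonded to the ester carbonyl and stays free (any over-benzylated material is 5 and is not lost).

**Step 7**
Reactants: 10 methyl 4-(benzyloxy)-2-hydroxy-6-methylbenzoate
Product: 11 methyl 4-(benzyloxy)-2-methoxy-6-methylbenzoate
Conditions: MeI (3 equiv), K2CO3 (2 equiv), DMF, 50 °C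
Reagents that add atoms: iodomethane, CI
Why: Williamson O-methylation of the remaining chelated phenol under more forcing conditions installs the ring B methyl ether.

**Step 8**
Reactants: 11 methyl 4-(benzyloxy)-2-methoxy-6-methylbenzoate; 3 N-methoxy-N-methylhexanamide
Product: 13 methyl 4-(benzyloxy)-2-methoxy-6-(2-oxoheptyl)benzoate, via benzylic lithio ester 12 (not isolated)
Conditions: LiN(iPr)2 (LDA, 2.2 equiv), THF, −78 °C; then 3 (1.3 equiv), −78 °C; then 1 M HCl quench
Reagents that add atoms: none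
Why: The same lateral deprotonation and crossed Claisen-type C-acylation as in step 3 builds the ring B 2-oxoheptyl chain.

**Step 9**
Reactants: 13 methyl 4-(benzyloxy)-2-methoxy-6-(2-oxoheptyl)benzoate
Product: 14 methyl 4-(benzyloxy)-2-methoxy-6-[(2-pentyl-1,3-dioxolan-2-yl)methyl]benzoate
Conditions: TMSOCH2CH2OTMS (2 equiv), TMSOTf (5 mol %), CH2Cl2, −78 → −20 °C; pyridine quench
Reagents that add atoms: 1,2-bis(trimethylsilyloxy)ethane, C[Si](C)(C)OCCO[Si](C)(C)C
Why: Noyori ketalisation as in step 4 protects the ketone before the basic ester cleavage.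

**Step 10**
Reactants: 14 methyl 4-(benzyloxy)-2-methoxy-6-[(2-pentyl-1,3-dioxolan-2-yl)methyl]benzoate
Product: 15 4-(benzyloxy)-2-methoxy-6-[(2-pentyl-1,3-dioxolan-2-yl)methyl]benzoic acid
Conditions: KOH (10 equiv), DMSO/H2O 4:1, 90 °C; then cold aq. KHSO4 to pH 4
Reagents that add atoms: potassium hydroxide, [K+].[OH-]
Why: Saponification of the hindered methyl ester as in step 5, with ketal and benzyl ether inert to base.

**Step 11**
Reactants: 15 4-(benzyloxy)-2-methoxy-6-[(2-pentyl-1,3-dioxolan-2-yl)methyl]benzoic acid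
Product: 16 4-hydroxy-2-methoxy-6-[(2-pentyl-1,3-dioxolan-2-yl)methyl]benzoic acid
Conditions: H2 (1 atm), 10% Pd/C, EtOAc, rt
Reagents that add atoms: none
Why: Catalytic hydrogenolysis of the aryl benzyl ether frees the 4-OH under neutral conditions that leave the dioxolane and the acid untouched.

**Step 12**
Reactants: 16 4-hydroxy-2-methoxy-6-[(2-pentyl-1,3-dioxolan-2-yl)methyl]benzoic acid
Product: 17 benzyl 4-hydroxy-2-methoxy-6-[(2-pentyl-1,3-dioxolan-2-yl)methyl]benzoate
Conditions: BnBr (1.1 equiv), KHCO3 (1.5 equiv), DMF, rt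
Reagents that add atoms: benzyl bromide, BrCc1ccccc1
Why: Chemoselective SN2 esterification: KHCO3 deprotonates only the carboxylic acid, so the carboxylate is benzylated and the phenol stays free.

**Step 13**
Reactants: 9 2,4-bis(benzyloxy)-6-[(2-pentyl-1,3-dioxolan-2-yl)methyl]benzoic acid; 17 benzyl 4-hydroxy-2-methoxy-6-[(2-pentyl-1,3-dioxolan-2-yl)methyl]benzoate
Product: 18 benzyl 4-({2,4-bis(benzyloxy)-6-[(2-pentyl-1,3-dioxolan-2-yl)methyl]benzoyl}oxy)-2-methoxy-6-[(2-pentyl-1,3-dioxolan-2-yl)methyl]benzoate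
Conditions: DCC (1.2 equiv), DMAP (0.2 equiv), CH2Cl2, 0 °C → rt
Reagents that add atoms: none
Why: Steglich esterification: DCC activates the hindered acid and DMAP relays the acyl group to the unhindered ring B phenol, while the ketal keeps the ring A ketone from enol-lactonising onto the activated carboxyl.

**Step 14**
Reactants: 18 the bis-dioxolane tribenzyl depside
Product: 19 benzyl 4-{[2,4-bis(benzyloxy)-6-(2-oxoheptyl)benzoyl]oxy}-2-methoxy-6-(2-oxoheptyl)benzoate
Conditions: 1 M aq. HCl/THF 1:4, rt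
Reagents that add atoms: water, O
Why: Acid-catalysed ketal hydrolysis releases both ketones at room temperature, conditions under which benzyl ethers, the benzyl ester and the aryl ester stay intact.

**Step 15**
Reactants: 19 benzyl 4-{[2,4-bis(benzyloxy)-6-(2-oxoheptyl)benzoyl]oxy}-2-methoxy-6-(2-oxoheptyl)benzoate
Product: 20 arthonioic acid, 4-{[2,4-dihydroxy-6-(2-oxoheptyl)benzoyl]oxy}-2-methoxy-6-(2-oxoheptyl)benzoic acid
Conditions: H2 (1 atm), 10% Pd/C, EtOAc, rt
Reagents that add atoms: none
Why: Catalytic hydrogenolysis removes the two benzyl ethers and the benzyl ester in one neutral operation, dialkyl ketones and the depside ester being inert to H2 over Pd/C.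

## Compound list

1 | hexanoyl chloride | CCCCCC(=O)Cl | starting material
2 | N,O-dimethylhydroxylamine hydrochloride | CNOC.Cl | starting material
3 | N-methoxy-N-methylhexanamide | CCCCCC(=O)N(C)OC | intermediate
4 | methyl 2,4-dihydroxy-6-methylbenzoate (methyl orsellinate) | COC(=O)c1c(C)cc(O)cc1O | starting material
5 | methyl 2,4-bis(benzyloxy)-6-methylbenzoate | COC(=O)c1c(C)cc(OCc2ccccc2)cc1OCc1ccccc1 | intermediate
6 | benzylic lithio ester (lithium dienolate) of 5, not isolated | COC(=O)c1c(C[Li])cc(OCc2ccccc2)cc1OCc1ccccc1 | intermediate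
7 | methyl 2,4-bis(benzyloxy)-6-(2-oxoheptyl)benzoate | CCCCCC(=O)Cc1cc(OCc2ccccc2)cc(OCc2ccccc2)c1C(=O)OC | intermediate
8 | methyl 2,4-bis(benzyloxy)-6-[(2-pentyl-1,3-dioxolan-2-yl)methyl]benzoate | CCCCCC1(Cc2cc(OCc3ccccc3)cc(OCc3ccccc3)c2C(=O)OC)OCCO1 | intermediate
9 | 2,4-bis(benzyloxy)-6-[(2-pentyl-1,3-dioxolan-2-yl)methyl]benzoic acid | CCCCCC1(Cc2cc(OCc3ccccc3)cc(OCc3ccccc3)c2C(=O)O)OCCO1 | intermediate
10 | methyl 4-(benzyloxy)-2-hydroxy-6-methylbenzoate | COC(=O)c1c(C)cc(OCc2ccccc2)cc1O | intermediate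
11 | methyl 4-(benzyloxy)-2-methoxy-6-methylbenzoate | COC(=O)c1c(C)cc(OCc2ccccc2)cc1OC | intermediate
12 | benzylic lithio ester (lithium dienolate) of 11, not isolated | COC(=O)c1c(C[Li])cc(OCc2ccccc2)cc1OC | intermediate
13 | methyl 4-(benzyloxy)-2-methoxy-6-(2-oxoheptyl)benzoate | CCCCCC(=O)Cc1cc(OCc2ccccc2)cc(OC)c1C(=O)OC | intermediate
14 | methyl 4-(benzyloxy)-2-methoxy-6-[(2-pentyl-1,3-dioxolan-2-yl)methyl]benzoate | CCCCCC1(Cc2cc(OCc3ccccc3)cc(OC)c2C(=O)OC)OCCO1 | intermediate
15 | 4-(benzyloxy)-2-methoxy-6-[(2-pentyl-1,3-dioxolan-2-yl)methyl]benzoic acid | CCCCCC1(Cc2cc(OCc3ccccc3)cc(OC)c2C(=O)O)OCCO1 | intermediate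
16 | 4-hydroxy-2-methoxy-6-[(2-pentyl-1,3-dioxolan-2-yl)methyl]benzoic acid | CCCCCC1(Cc2cc(O)cc(OC)c2C(=O)O)OCCO1 | intermediate
17 | benzyl 4-hydroxy-2-methoxy-6-[(2-pentyl-1,3-dioxolan-2-yl)methyl]benzoate | CCCCCC1(Cc2cc(O)cc(OC)c2C(=O)OCc2ccccc2)OCCO1 | intermediate
18 | benzyl 4-({2,4-bis(benzyloxy)-6-[(2-pentyl-1,3-dioxolan-2-yl)methyl]benzoyl}oxy)-2-methoxy-6-[(2-pentyl-1,3-dioxolan-2-yl)methyl]benzoate | CCCCCC1(Cc2cc(OCc3ccccc3)cc(OCc3ccccc3)c2C(=O)Oc2cc(CC3(CCCCC)OCCO3)c(C(=O)OCc3ccccc3)c(OC)c2)OCCO1 | intermediate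
19 | benzyl 4-{[2,4-bis(benzyloxy)-6-(2-oxoheptyl)benzoyl]oxy}-2-methoxy-6-(2-oxoheptyl)benzoate | CCCCCC(=O)Cc1cc(OCc2ccccc2)cc(OCc2ccccc2)c1C(=O)Oc1cc(CC(=O)CCCCC)c(C(=O)OCc2ccccc2)c(OC)c1 | intermediate
20 | arthonioic acid | CCCCCC(=O)Cc1cc(O)cc(O)c1C(=O)Oc1cc(CC(=O)CCCCC)c(C(=O)O)c(OC)c1 | target

## Summary

Total step count: 15.
Longest linear sequence: 10 steps (4 → 10 → 11 → 13 → 14 → 15 → 16 → 17 → 18 → 19 → 20; steps 6–15).

**Three steps most likely to fail, with fallbacks**

Step 3 (Claisen-type acylation of the lateral anion). The risk is proton transfer from the α-CH2 of the amide to the benzylic anion, which returns 5, and partial cyclisation of any ketone liberated before the quench. The fallback sets out from 5 and replaces the acylation by a directed aldol addition followed by oxidation. The same anion (LiN(iPr)2, THF, −78 °C) is treated with hexanal, which is far more electrophilic than the amide, and quenched at −78 °C with acetic acid. This gives racemic methyl 2,4-bis(benzyloxy)-6-(2-hydroxyheptyl)benzoate F1, which is kept cold to forestall lactonisation. Crude F1 is oxidised at once with Dess–Martin periodinane in NaHCO3-buffered CH2Cl2, which erases the carbinol centre and returns to the route at 7.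

Step 13 (Steglich depside coupling). The risk is that the di-ortho-substituted O-acylisourea rearranges to the N-acylurea faster than it is intercepted. The fallback sets out from 9 and 17 and uses a preformed acid chloride and a preformed phenolate. Acid 9 is treated with 1-chloro-N,N,2-trimethylprop-1-en-1-amine in CH2Cl2 at rt, which is neutral and safe for the ketal. This gives 2,4-bis(benzyloxy)-6-[(2-pentyl-1,3-dioxolan-2-yl)methyl]benzoyl chloride F2. Separately, 17 is deprotonated with NaH in THF at 0 °C to sodium 4-[(benzyloxy)carbonyl]-3-methoxy-5-[(2-pentyl-1,3-dioxolan-2-yl)methyl]phenolate F3. Adding F2 to F3 gives the aryl ester and returns to the route at 18.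

Step 14 (unmasking both ketones next to the aryl ester). The risk is incomplete hydrolysis, or acid-induced enol-lactonisation of the ring A ketone onto the depside carbonyl with loss of the ring B phenol. The fallback sets out from 18 and reverses the order of the endgame. Hydrogenolysis first (H2, 10% Pd/C, EtOAc, rt) gives 4-({2,4-dihydroxy-6-[(2-pentyl-1,3-dioxolan-2-yl)methyl]benzoyl}oxy)-2-methoxy-6-[(2-pentyl-1,3-dioxolan-2-yl)methyl]benzoic acid F4. In F4 the depside carbonyl is chelated and deactivated by the free 2-OH of ring A, as in the stable natural product. Mild ketal hydrolysis of F4 (0.5 M aq. HCl/THF, rt) then returns to the route at 20.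

## Further compounds

F1 | step 3 | methyl 2,4-bis(benzyloxy)-6-(2-hydroxyheptyl)benzoate (racemic) | CCCCCC(O)Cc1cc(OCc2ccccc2)cc(OCc2ccccc2)c1C(=O)OC
F2 | step 13 | 2,4-bis(benzyloxy)-6-[(2-pentyl-1,3-dioxolan-2-yl)methyl]benzoyl chloride | CCCCCC1(Cc2cc(OCc3ccccc3)cc(OCc3ccccc3)c2C(=O)Cl)OCCO1
F3 | step 13 | sodium 4-[(benzyloxy)carbonyl]-3-methoxy-5-[(2-pentyl-1,3-dioxolan-2-yl)methyl]phenolate | CCCCCC1(Cc2cc([O-])cc(OC)c2C(=O)OCc2ccccc2)OCCO1.[Na+]
F4 | step 14 | 4-({2,4-dihydroxy-6-[(2-pentyl-1,3-dioxolan-2-yl)methyl]benzoyl}oxy)-2-methoxy-6-[(2-pentyl-1,3-dioxolan-2-yl)methyl]benzoic acid | CCCCCC1(Cc2cc(O)cc(O)c2C(=O)Oc2cc(CC3(CCCCC)OCCO3)c(C(=O)O)c(OC)c2)OCCO1
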